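## Retrosynthetic overview

1. Isodojaponin D ⇐ C16 α-methylenation and C19 desilylation of a tetracyclic β-keto spirolactone; the D ring is closed last.
2. D ring and C8 quaternary centre ⇐ Cu–H reductive nitrile (Thorpe-type) cyclisation of an α-alkylidene spirolactone; lactone ⇐ aldehyde reduction and lactonisation.
3. Key C9–C10 bond ⇐ Pd-catalysed allylic alkylation joining a ring-A 2-formylcyclohexanone with a ring-C cyclohexenyl carbonate.
4. Ring A ⇐ catalytic asymmetric Diels–Alder (2-silyloxydiene + methacrolein); ring C ⇐ organocatalytic Michael/aldol condensation, CBS reduction, Pd carbonylation.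
5. Ring order: A and C in parallel → lactone ring → D.

Assumption: atoms are labelled with ent-kaurane numbering (C1–C20); the C10 epimers of compound 9 are inconsequential because C10 becomes sp² in compound 10.

## Route

### Ring-A fragment

**Step 1**
Reactants: 1 allyl acetate; 2 methyl vinyl ketone
Product: 3 (E)-4-oxopent-2-en-1-yl acetate
Conditions: Hoveyda–Grubbs II (2 mol %), CH2Cl2, 40 °C
Reagents that add atoms: none
Why: Olefin cross-metathesis of a type I allyl ester with a type II enone gives the E cross product and joins C6–C5 to C10–C1–C2.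

**Step 2**
Reactants: 3 (E)-4-oxopent-2-en-1-yl acetate
Product: 4 (E)-4-[(triisopropylsilyl)oxy]penta-2,4-dien-1-yl acetate
Conditions: TIPSOTf, Et3N, CH2Cl2, 0 °C
Reagents that add atoms: TIPSOTf, CC(C)[Si](C(C)C)(C(C)C)OS(=O)(=O)C(F)(F)F
Why: Soft enolisation of the methyl ketone toward CH3 gives the cross-conjugated 2-silyloxydiene with the E alkene retained.

**Step 3**
Reactants: 4 the silyloxydiene; 5 methacrolein
Product: 6 [(1S,6R)-6-formyl-6-methyl-3-(triisopropylsilyloxy)cyclohex-2-en-1-yl]methyl acetate (CHO cis to CH2OAc)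
Conditions: (R)-o-tolyl-CBS-oxazaborolidine·HNTf2 (20 mol %), CH2Cl2, −78 °C
Reagents that add atoms: none
Why: Corey oxazaborolidinium-catalysed Diels–Alder, in which the 2-silyloxy ("para") and terminal alkyl ("ortho") effects fix C2–C3/C5–C4 bonding, endo-CHO addition to the E-diene places C19 cis to C6, and the catalyst exposes one enal face to set C4 and C5.

**Step 4**
Reactants: 6 the Diels–Alder aldehyde
Product: 7 [(1S,6R)-6-(hydroxymethyl)-6-methyl-3-(triisopropylsilyloxy)cyclohex-2-en-1-yl]methyl acetate
Conditions: NaBH4, MeOH/THF, −20 °C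
Reagents that add atoms: none
Why: Chemoselective borohydride reduction of the neopentyl aldehyde gives the C19 alcohol while the silyl enol ether and acetate survive.

**Step 5**
Reactants: 7 the C19 alcohol
Product: 8 [(1S,6R)-6-{[(tert-butyldiphenylsilyl)oxy]methyl}-6-methyl-3-(triisopropylsilyloxy)cyclohex-2-en-1-yl]methyl acetate
Conditions: TBDPSCl, imidazole, DMAP (cat.), DMF, rt
Reagents that add atoms: TBDPSCl, CC(C)(C)[Si](Cl)(c1ccccc1)c1ccccc1
Why: Standard silylation differentiates O19 (TBDPS, removed last) from O6 (acetate, kept to the end).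

**Step 6**
Reactants: 8 the silyl enol ether
Product: 9 [6-{[(tert-butyldiphenylsilyl)oxy]methyl}-2-(dimethoxymethyl)-6-methyl-3-oxocyclohexyl]methyl acetate (ring stereocentres as in 8; C2 epimers)
Conditions: HC(OMe)3, BF3·OEt2, CH2Cl2, −78 → −30 °C
Reagents that add atoms: trimethyl orthoformate, COC(OC)OC
Why: Mukaiyama-type addition of the regiodefined C1=C10 silyl enol ether to the dimethoxycarbenium ion installs C20 only at C10.

**Step 7**
Reactants: 9 the β-keto acetal
Product: 10 [6-{[(tert-butyldiphenylsilyl)oxy]methyl}-2-(hydroxymethylene)-6-methyl-3-oxocyclohexyl]methyl acetate (H-bonded enol of the 2-formyl ketone; C4/C5 as in 8)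
Conditions: 2 M HCl, THF, 0 °C → rt
Reagents that add atoms: water, O
Why: Acetal hydrolysis gives the acidic 2-formyl ketone, a soft 1,3-dicarbonyl pronucleophile at C10.

### Ring-C fragment

**Step 8**
Reactants: 11 4-pentenenitrile
Product: 12 4-oxobutanenitrile
Conditions: O3, CH2Cl2, −78 °C; then PPh3
Reagents that add atoms: ozone, [O-][O+]=O
Why: Ozonolysis with reductive work-up gives the unstable cyano aldehyde fresh (C14, C13, C16, C15).

**Step 9**
Reactants: 12 4-oxobutanenitrile; 2 methyl vinyl ketone
Product: 13 (S)-3-formyl-6-oxoheptanenitrile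
Conditions: (S)-α,α-diphenylprolinol methyl ether (5 mol %), ethyl 3,4-dihydroxybenzoate (20 mol %), neat, 4 °C
Reagents that add atoms: none
Why: Enamine-catalysed Michael addition of the aldehyde to the enone, with the diarylprolinol ether shielding one enamine face, sets C13.

**Step 10**
Reactants: 13 the keto aldehyde
Product: 14 (S)-2-(4-oxocyclohex-2-en-1-yl)acetonitrile
Conditions: 0.1 M aq KOH, n-Bu4NOH (cat.), Et2O/THF, reflux
Reagents that add atoms: none
Why: Intramolecular aldol condensation of the methyl ketone onto the aldehyde closes ring C as the 4-substituted cyclohexenone.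

**Step 11**
Reactants: 14 the enone
Product: 15 (S)-2-(3-iodo-4-oxocyclohex-2-en-1-yl)acetonitrile
Conditions: I2, pyridine, CH2Cl2, 0 °C → rt
Reagents that add atoms: iodine, II
Why: Johnson α-iodination of the enone (pyridine addition–iodination–elimination) places the handle for C7 on C8.

**Step 12**
Reactants: 15 the α-iodoenone
Product: 16 2-[(1S,4R)-4-hydroxy-3-iodocyclohex-2-en-1-yl]acetonitrile (OH trans to CH2CN)
Conditions: (S)-Me-CBS (20 mol %), catecholborane, toluene, −78 °C
Reagents that add atoms: none
Why: CBS reduction, with the α-iodoalkene as the large group, gives the (R)-carbinol under reagent control and so the 1,4-trans relationship to C13.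

**Step 13**
Reactants: 16 the iodo allylic alcohol
Product: 17 2,2,2-trifluoroethyl (3S,6R)-3-(cyanomethyl)-6-hydroxycyclohex-1-ene-1-carboxylate
Conditions: Pd(OAc)2 (5 mol %), PPh3, CO (1 atm), CF3CH2OH, Et3N, DMF, 50 °C
Reagents that add atoms: carbon monoxide, [C-]#[O+]; 2,2,2-trifluoroethanol, OCC(F)(F)F
Why: Pd-catalysed alkoxycarbonylation of the vinyl iodide installs C7 as an activated ester that will lactonise readily.

**Step 14**
Reactants: 17 the hydroxy ester
Product: 18 2,2,2-trifluoroethyl (3S,6R)-6-[(tert-butoxycarbonyl)oxy]-3-(cyanomethyl)cyclohex-1-ene-1-carboxylate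
Conditions: Boc2O, DMAP (cat.), CH2Cl2, 0 °C
Reagents that add atoms: Boc2O, CC(C)(C)OC(=O)OC(=O)OC(C)(C)C
Why: Carbonate formation gives a cyclic Morita–Baylis–Hillman-type allylic electrophile that releases its own base (t-BuO⁻) on ionisation.

### Union and end game

**Step 15**
Reactants: 10 the ring-A 2-formyl ketone; 18 the ring-C carbonate
Product: 19 coupled keto aldehyde: C10 quaternary (C20 = CHO cis to C6 and C19; C1 ketone), bonded to C9 of the trifluoroethyl cyclohex-1-ene-carboxylate, with C10 trans to the C13 CH2CN across ring C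
Conditions: Pd2(dba)3·CHCl3 (2.5 mol %), PPh3 (10 mol %), THF, 0 °C → rt
Reagents that add atoms: none
Why: Tsuji–Trost allylic alkylation, in which ionisation and attack both proceed anti to Pd so the C9–C10 bond forms with retention (trans to CH2CN) at the allyl terminus remote from C13, and the enol is attacked on the face anti to the C5 CH2OAc and the axial C19 CH2OTBDPS, setting C10.

**Step 16**
Reactants: 19 the coupled keto aldehyde
Product: 20 spiro δ-lactone (C20–O–C7(=O)–C8=C14) with the C1 ketone intact
Conditions: NaBH4 (0.4 equiv), THF/MeOH, −78 °C; AcOH; then CSA (cat.), CH2Cl2, rt (one pot)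
Reagents that add atoms: none
Why: The aldehyde is reduced selectively over the hindered ketone and the C20 alkoxide closes onto the activated trifluoroethyl ester, so only the 7,20-lactone can form while O1 is still a ketone.

**Step 17**
Reactants: 20 the spirolactone ketone
Product: 21 C1 (equatorial) alcohol, OH cis to C20
Conditions: NaBH4, CeCl3·7H2O, MeOH/THF, −40 °C; AcOH quench
Reagents that add atoms: none
Why: Luche-type 1,2-reduction with axial hydride delivery anti to the axial C20 gives the equatorial C1 alcohol without touching the alkylidene lactone.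

**Step 18**
Reactants: 21 the C1 alcohol
Product: 22 C1 acetate (α-alkylidene spirolactone nitrile; C1 and C6 acetates, C19 OTBDPS)
Conditions: Ac2O, DMAP, pyridine, CH2Cl2, 0 °C
Reagents that add atoms: acetic anhydride, CC(=O)OC(C)=O
Why: Immediate acetylation installs the C1 acetate of the target and blocks translactonisation to the 1,7-lactone.

**Step 19**
Reactants: 22 the α-alkylidene spirolactone nitrile
Product: 23 tetracyclic β-keto spirolactone (bicyclo[3.2.1]octanone D ring: C15 ketone, C16 CH2, C8 quaternary)
Conditions: Cu(OAc)2 (10 mol %), 1,2-bis(diphenylphosphino)benzene (10 mol %), TMDS, toluene, rt; then 1 M HCl, THF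
Reagents that add atoms: water, O
Why: Proposed new method: Cu–H-catalysed reductive Thorpe (Blaise-type) cyclisation, in which L2Cu–H adds hydride to C14 of the alkylidene lactone, the C8 copper enolate adds to the Cu-coordinated nitrile carbon (C15) in a 5-exo-dig closure possible only on the ring-C face bearing the CH2CN arm (setting C8 with C7 cis to C10), the N-cuprio imine is silylated to regenerate Cu–H, and acid work-up hydrolyses the imine to the ketone; the closest known chemistry is the Cu–H (Stryker-type) reductive aldol cyclisation of enoates and the zinc-enolate Blaise/Thorpe–Ziegler additions to nitriles.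

**Step 20**
Reactants: 23 the β-keto spirolactone
Product: 24 19-O-TBDPS isodojaponin D (C16=C17 exo-methylene enone)
Conditions: (Me2N)2CH2, Ac2O, DMF, 95 °C
Reagents that add atoms: bis(dimethylamino)methane, CN(C)CN(C)C
Why: In situ iminium (Mannich) reaction and amine elimination methylenates C16, the only enolisable position of the C15 ketone, without strong base.

**Step 21**
Reactants: 24 the TBDPS ether
Product: 25 isodojaponin D
Conditions: HF·pyridine, THF/pyridine, 0 °C → rt
Reagents that add atoms: none
Why: Buffered fluoride cleaves the primary silyl ether while the acetates, lactone and exo-methylene enone are stable.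

## Compound list

1 | allyl acetate | C=CCOC(C)=O | starting material
2 | methyl vinyl ketone | C=CC(C)=O | starting material
3 | (E)-4-oxopent-2-en-1-yl acetate | CC(=O)/C=C/COC(C)=O | intermediate
4 | (E)-4-[(triisopropylsilyl)oxy]penta-2,4-dien-1-yl acetate | C=C(O[Si](C(C)C)(C(C)C)C(C)C)/C=C/COC(C)=O | intermediate
5 | methacrolein | C=C(C)C=O | starting material
6 | [(1S,6R)-6-formyl-6-methyl-3-(triisopropylsilyloxy)cyclohex-2-en-1-yl]methyl acetate | CC(=O)OC[C@H]1C=C(O[Si](C(C)C)(C(C)C)C(C)C)CC[C@@]1(C)C=O | intermediate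
7 | [(1S,6R)-6-(hydroxymethyl)-6-methyl-3-(triisopropylsilyloxy)cyclohex-2-en-1-yl]methyl acetate | CC(=O)OC[C@H]1C=C(O[Si](C(C)C)(C(C)C)C(C)C)CC[C@@]1(C)CO | intermediate
8 | [(1S,6R)-6-(TBDPS-oxymethyl)-6-methyl-3-(triisopropylsilyloxy)cyclohex-2-en-1-yl]methyl acetate | CC(=O)OC[C@H]1C=C(O[Si](C(C)C)(C(C)C)C(C)C)CC[C@@]1(C)CO[Si](c1ccccc1)(c1ccccc1)C(C)(C)C | intermediate
9 | [6-(TBDPS-oxymethyl)-2-(dimethoxymethyl)-6-methyl-3-oxocyclohexyl]methyl acetate (C2 epimers) | CC(=O)OC[C@H]1C(C(OC)OC)C(=O)CC[C@@]1(C)CO[Si](c1ccccc1)(c1ccccc1)C(C)(C)C | intermediate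
10 | [6-(TBDPS-oxymethyl)-2-(hydroxymethylene)-6-methyl-3-oxocyclohexyl]methyl acetate (Z-enol) | CC(=O)OC[C@H]1C(=CO)C(=O)CC[C@@]1(C)CO[Si](c1ccccc1)(c1ccccc1)C(C)(C)C | intermediate
11 | 4-pentenenitrile | C=CCCC#N | starting material
12 | 4-oxobutanenitrile | N#CCCC=O | intermediate
13 | (S)-3-formyl-6-oxoheptanenitrile | O=C[C@H](CC#N)CCC(C)=O | intermediate
14 | (S)-2-(4-oxocyclohex-2-en-1-yl)acetonitrile | N#CC[C@H]1C=CC(=O)CC1 | intermediate
15 | (S)-2-(3-iodo-4-oxocyclohex-2-en-1-yl)acetonitrile | N#CC[C@H]1C=C(I)C(=O)CC1 | intermediate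
16 | 2-[(1S,4R)-4-hydroxy-3-iodocyclohex-2-en-1-yl]acetonitrile | N#CC[C@H]1C=C(I)[C@H](O)CC1 | intermediate
17 | 2,2,2-trifluoroethyl (3S,6R)-3-(cyanomethyl)-6-hydroxycyclohex-1-ene-1-carboxylate | N#CC[C@H]1C=C(C(=O)OCC(F)(F)F)[C@H](O)CC1 | intermediate
18 | 2,2,2-trifluoroethyl (3S,6R)-6-[(tert-butoxycarbonyl)oxy]-3-(cyanomethyl)cyclohex-1-ene-1-carboxylate | N#CC[C@H]1C=C(C(=O)OCC(F)(F)F)[C@H](OC(=O)OC(C)(C)C)CC1 | intermediate
19 | coupled keto aldehyde (C9–C10 bond; C10 bears CHO, C1 ketone) | N#CC[C@H]1C=C(C(=O)OCC(F)(F)F)[C@@H](CC1)[C@]1(C=O)C(=O)CC[C@@](C)(CO[Si](c2ccccc2)(c2ccccc2)C(C)(C)C)[C@H]1COC(C)=O | intermediate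
20 | α-alkylidene spiro-δ-lactone, C1 ketone | N#CC[C@H]1C=C2C(=O)OC[C@]3(C(=O)CC[C@@](C)(CO[Si](c4ccccc4)(c4ccccc4)C(C)(C)C)[C@H]3COC(C)=O)[C@@H]2CC1 | intermediate
21 | α-alkylidene spirolactone, C1 alcohol | N#CC[C@H]1C=C2C(=O)OC[C@]3([C@@H](O)CC[C@@](C)(CO[Si](c4ccccc4)(c4ccccc4)C(C)(C)C)[C@H]3COC(C)=O)[C@@H]2CC1 | intermediate
22 | α-alkylidene spirolactone, C1 acetate | N#CC[C@H]1C=C2C(=O)OC[C@]3([C@@H](OC(C)=O)CC[C@@](C)(CO[Si](c4ccccc4)(c4ccccc4)C(C)(C)C)[C@H]3COC(C)=O)[C@@H]2CC1 | intermediate
23 | 17-nor-15-oxo tetracyclic spirolactone, 19-OTBDPS | C1C(=O)[C@]23C[C@H]1CC[C@H]2[C@]1(COC3=O)[C@@H](OC(C)=O)CC[C@@](C)(CO[Si](c2ccccc2)(c2ccccc2)C(C)(C)C)[C@H]1COC(C)=O | intermediate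
24 | 19-O-TBDPS isodojaponin D | C=C1C(=O)[C@]23C[C@H]1CC[C@H]2[C@]1(COC3=O)[C@@H](OC(C)=O)CC[C@@](C)(CO[Si](c2ccccc2)(c2ccccc2)C(C)(C)C)[C@H]1COC(C)=O | intermediate
25 | isodojaponin D | C=C1C(=O)[C@]23C[C@H]1CC[C@H]2[C@]1(COC3=O)[C@@H](OC(C)=O)CC[C@@](C)(CO)[C@H]1COC(C)=O | target

## Step count and risks

Total steps: 21 (ring-A branch 7, ring-C branch 7, common end game 7).
Longest linear sequence: 14 steps (steps 1–7 then 15–21; the branch through steps 8–14 is also 14), which is two thirds of the total.

Steps most likely to fail: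

1. **Step 19 (the proposed Cu–H reductive Thorpe cyclisation).** Risks are simple protonation to the saturated lactone, acetyl transfer from the C1 acetate to the C8 enolate, and sluggish addition to the nitrile. Fallback with known chemistry:
   - make the ring-C fragment from 4-pentenal instead of 12, so C13 carries an allyl group, and carry O1 as a silyl ether;
   - after lactonisation, do a Stryker conjugate reduction, form the silyl ketene acetal (KHMDS/TBSCl), and run a Pd(OAc)2-mediated oxidative 5-exo cyclisation onto the allyl group to close the bicyclo[3.2.1]octane with a C15 exo-methylene;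
   - ozonolyse to the C15 ketone, then methylenate and exchange protecting groups.

2. **Step 15 (Pd allylic alkylation forming the hindered C9–C10 bond).** Risks are attack at C14 instead of C9, O-allylation, and low reactivity at the quaternary centre. Fallback: abandon the allylic alkylation and build the spirolactone by a radical route:
   - convert ring A to its C10–C20 exocyclic epoxide and couple it with 2,2,2-trifluoroethyl acrylate under Cp2TiCl (reductive epoxide opening, Giese addition, lactonisation);
   - α-alkylate the lactone with an iodide carrying C11–C16, desaturate, and close ring C by SmI2 ketyl–olefin cyclisation.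

3. **Step 3 (asymmetric Diels–Alder).** Risks are endo/exo selectivity, the sense and level of enantioselectivity (the (R)-catalyst assignment rests on the Corey model and should be confirmed), and ionisation of the allylic acetate. Fallback: run the cycloaddition racemically (Me2AlCl or thermal) and resolve instead, either by lipase-mediated acylation of alcohol 7 or by coupling racemic 10 with enantiopure 18 and separating the diastereomers of 19.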